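**Retrosynthetic overview**
- The target is 1-[(2R,5R)-5-butyloxolan-2-yl]hexadecan-2-one, a 2,5-cis oxolane (O1, C2–C5) and the only ring.
- The strategy rests on the ring bond C3–C4, which lies between the two ether carbinol carbons C2 (bearing C1'H2–C2'(=O)–tetradecyl) and C5 (bearing butyl). As C3=C4 it is the seam of a ring-closing metathesis of a bis-allylic ether whose halves meet at O1.
- Disconnections, backwards: C2'–tetradecyl (Grignard addition to a C2 acetaldehyde arm, carried as a benzyloxyethyl group); C3=C4 (metathesis, the single ring-forming event, followed by hydrogenation); O1–C2 (iridium-catalysed allylic etherification of a linear (E)-allylic carbonate by the alkoxide of (R)-hept-1-en-3-ol).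
- Stereocentres: C5 comes from lipase resolution of hept-1-en-3-ol and C2 from the chiral iridium catalyst; metathesis and hydrogenation create none.

Key step: step 6

Assumption: the (Ra,Rc,Rc) antipode of the phosphoramidite is taken as the one that directs the alkoxide to the face of the alkyl-substituted allyl terminus giving the (3S) ether carbon; the sense is checked on a small scale first, and the mirror-image ligand is used with no other change if it proves opposite.

**Route**

Step 1
Reactants: 1 rac-hept-1-en-3-ol
Product: 2 (3R)-hept-1-en-3-ol
Conditions: Novozym 435 (immobilised Candida antarctica lipase B), vinyl acetate, hexane, 30 °C, taken somewhat past half conversion; chromatography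
Reagents that add atoms: none
Why: Lipase-catalysed kinetic resolution by transesterification, in which the Kazlauskas rule (vinyl as the medium group, butyl as the large group) predicts faster acetylation of the (S)-alcohol, so the slow-reacting (R)-alcohol that becomes C5 should be left in high enantiomeric purity.

Step 2
Reactants: 3 3-(benzyloxy)propanal
Product: 4 ethyl (2E)-5-(benzyloxy)pent-2-enoate
Conditions: (EtO)2P(O)CH2CO2Et, LiCl, DBU, MeCN, 0 °C to rt
Reagents that add atoms: triethyl phosphonoacetate, CCOC(=O)CP(=O)(OCC)OCC
Why: Horner–Wadsworth–Emmons olefination under Masamune–Roush conditions, where the mild amine base avoids β-elimination of benzyl alcohol from the aldehyde and the stabilised phosphonate anion gives the (E)-enoate.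

Step 3
Reactants: 4 ethyl (2E)-5-(benzyloxy)pent-2-enoate
Product: 5 (2E)-5-(benzyloxy)pent-2-en-1-ol
Conditions: iBu2AlH (2.2 equiv), CH2Cl2, −78 °C; aq. potassium sodium tartrate
Reagents that add atoms: none
Why: 1,2-Reduction of the enoate by the aluminium hydride at low temperature gives the allylic alcohol without changing the alkene geometry or the benzyl ether.

Step 4
Reactants: 5 (2E)-5-(benzyloxy)pent-2-en-1-ol
Product: 6 tert-butyl (2E)-5-(benzyloxy)pent-2-en-1-yl carbonate
Conditions: Boc2O, Bu4NHSO4 (cat.), aq. NaOH, CH2Cl2, 0 °C to rt
Reagents that add atoms: di-tert-butyl dicarbonate, CC(C)(C)OC(=O)OC(=O)OC(C)(C)C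
Why: Phase-transfer O-acylation of the primary alcohol gives the tert-butyl carbonate, chosen because the tert-butoxide released on ionisation is too hindered to compete with the alkoxide nucleophile of step 5 or to exchange with the carbonate.

Step 5
Reactants: 2 (3R)-hept-1-en-3-ol; 6 tert-butyl (2E)-5-(benzyloxy)pent-2-en-1-yl carbonate
Product: 9 benzyl (3S)-3-[(3R)-hept-1-en-3-yloxy]pent-4-en-1-yl ether, via lithium (3R)-hept-1-en-3-olate 7 (not isolated), via cuprous (3R)-hept-1-en-3-olate 8 (not isolated)
Conditions: 2 (1.5 equiv), n-BuLi, THF, 0 °C; CuI, rt; then 6, [Ir(cod)Cl]2 (2 mol %), (Ra,Rc,Rc)-O,O'-(1,1'-binaphthyl-2,2'-diyl) N,N-bis(1-phenylethyl)phosphoramidite (4 mol %), THF, 0 °C to rt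
Reagents that add atoms: none
Why: Iridium-catalysed asymmetric allylic etherification, in which the cyclometalated iridium–phosphoramidite complex ionises the linear carbonate to an allyliridium species and the soft cuprous alkoxide attacks the substituted terminus anti to the metal, giving the branched ether with the ligand (not the resident centre of 2) fixing C2 as the (3S) carbon, while the carbinol C–O bond of 2 is never broken.

Step 6
Reactants: 9 benzyl (3S)-3-[(3R)-hept-1-en-3-yloxy]pent-4-en-1-yl ether
Product: 10 (2S,5R)-2-[2-(benzyloxy)ethyl]-5-butyl-2,5-dihydrofuran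
Conditions: second-generation Grubbs catalyst RuCl2(H2IMes)(PCy3)(=CHPh) (2–3 mol %), 1,4-benzoquinone (10 mol %), CH2Cl2 (0.02 M), 40 °C; ethyl vinyl ether quench
Reagents that add atoms: none
Why: The benzylidene of the catalyst exchanges with one vinyl group of 9 to give a ruthenium alkylidene, which adds across the other vinyl group in an intramolecular [2+2] cycloaddition; cycloreversion of the ruthenacyclobutane expels ethylene and leaves the C3=C4 double bond. The closest known reaction type is ring-closing olefin metathesis of bis-allylic ethers to 2,5-dihydrofurans. The oxolane ring (O1, C2, C3, C4, C5) is closed as a five-membered ring by joining the two terminal alkene carbons of a 1,6-diene, a closure favoured by the short ether tether and made irreversible by loss of ethylene. No stereocentre is formed: C2 (set by the iridium catalyst in step 5) and C5 (set by the resolution in step 1) are sp3 ether carbons that the carbene chemistry does not touch, so their relationship is delivered unchanged as the 2,5-cis arrangement of 10. The step needs ring closure over intermolecular metathesis, secured by high dilution and the five-membered ring size, and it needs the new alkene to stay at C3=C4, since a ruthenium hydride-induced shift into conjugation with O1 would flatten C2 or C5; 1,4-benzoquinone as hydride scavenger, a short reaction time and quenching of the carbene before concentration guard against this.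

Step 7
Reactants: 10 (2S,5R)-2-[2-(benzyloxy)ethyl]-5-butyl-2,5-dihydrofuran
Product: 11 2-[(2R,5R)-5-butyloxolan-2-yl]ethan-1-ol
Conditions: H2 (1 atm), 10% Pd/C, EtOH, rt
Reagents that add atoms: none
Why: Heterogeneous catalytic hydrogenation saturates the disubstituted ring alkene by syn addition, which creates no stereocentre, and hydrogenolysis of the benzylic C–O bond under the same conditions frees the primary alcohol.

Step 8
Reactants: 11 2-[(2R,5R)-5-butyloxolan-2-yl]ethan-1-ol
Product: 12 2-[(2R,5R)-5-butyloxolan-2-yl]acetaldehyde
Conditions: TEMPO (10 mol %), PhI(OAc)2, CH2Cl2, rt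
Reagents that add atoms: none
Why: TEMPO-catalysed oxoammonium oxidation stops at the aldehyde under non-basic conditions, so the β-alkoxy aldehyde is not exposed to base that could open the ring by retro-oxa-Michael reaction and epimerise C2.

Step 9
Reactants: 12 2-[(2R,5R)-5-butyloxolan-2-yl]acetaldehyde; 13 1-bromotetradecane
Product: 15 (2RS)-1-[(2R,5R)-5-butyloxolan-2-yl]hexadecan-2-ol, via tetradecylmagnesium bromide 14 (not isolated)
Conditions: 13, Mg, THF, 50 °C; then 12, THF, −78 to 0 °C; sat. aq. NH4Cl
Reagents that add atoms: none
Why: Grignard formation and 1,2-addition to the aldehyde forms the C2'–tetradecyl bond, the new carbinol centre arising as a mixture of epimers that is of no consequence because it is oxidised in step 10.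

Step 10
Reactants: 15 (2RS)-1-[(2R,5R)-5-butyloxolan-2-yl]hexadecan-2-ol
Product: 16 1-[(2R,5R)-5-butyloxolan-2-yl]hexadecan-2-one
Conditions: Dess–Martin periodinane, pyridine, CH2Cl2, 0 °C to rt
Reagents that add atoms: none
Why: Dess–Martin oxidation of the secondary alcohol under pyridine-buffered, near-neutral conditions gives the ketone and removes the stereorandom carbinol centre without epimerising C2 of the β-alkoxy ketone.

**Compound list**
1 | rac-hept-1-en-3-ol | CCCCC(O)C=C | starting material
2 | (3R)-hept-1-en-3-ol | CCCC[C@@H](O)C=C | intermediate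
3 | 3-(benzyloxy)propanal | O=CCCOCc1ccccc1 | starting material
4 | ethyl (2E)-5-(benzyloxy)pent-2-enoate | CCOC(=O)/C=C/CCOCc1ccccc1 | intermediate
5 | (2E)-5-(benzyloxy)pent-2-en-1-ol | OC/C=C/CCOCc1ccccc1 | intermediate
6 | tert-butyl (2E)-5-(benzyloxy)pent-2-en-1-yl carbonate | CC(C)(C)OC(=O)OC/C=C/CCOCc1ccccc1 | intermediate
7 | lithium (3R)-hept-1-en-3-olate | CCCC[C@@H](O[Li])C=C | intermediate
8 | cuprous (3R)-hept-1-en-3-olate | CCCC[C@@H](O[Cu])C=C | intermediate
9 | benzyl (3S)-3-[(3R)-hept-1-en-3-yloxy]pent-4-en-1-yl ether | C=C[C@@H](CCCC)O[C@H](C=C)CCOCc1ccccc1 | intermediate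
10 | (2S,5R)-2-[2-(benzyloxy)ethyl]-5-butyl-2,5-dihydrofuran (2,5-cis) | c1ccccc1COCC[C@H]2C=C[C@@H](CCCC)O2 | intermediate
11 | 2-[(2R,5R)-5-butyloxolan-2-yl]ethan-1-ol | OCC[C@H]1CC[C@@H](CCCC)O1 | intermediate
12 | 2-[(2R,5R)-5-butyloxolan-2-yl]acetaldehyde | O=CC[C@H]1CC[C@@H](CCCC)O1 | intermediate
13 | 1-bromotetradecane | CCCCCCCCCCCCCCBr | starting material
14 | tetradecylmagnesium bromide | CCCCCCCCCCCCCC[Mg]Br | intermediate
15 | (2RS)-1-[(2R,5R)-5-butyloxolan-2-yl]hexadecan-2-ol | CCCCCCCCCCCCCCC(O)C[C@H]1CC[C@@H](CCCC)O1 | intermediate
16 | 1-[(2R,5R)-5-butyloxolan-2-yl]hexadecan-2-one | CCCCCCCCCCCCCCC(=O)C[C@H]1CC[C@@H](CCCC)O1 | target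

**Step count**
Total steps: 10. Longest linear sequence: 9 steps (steps 2–10, from 3-(benzyloxy)propanal).

**Steps most likely to fail, with fallbacks**

Step 5. The hindered secondary cuprous alkoxide may attack the unsubstituted allyl terminus (linear ether), turnover with the alkyl-substituted carbonate may be slow, or catalyst control may be eroded by the resident centre of the alkoxide, lowering the diastereomeric purity at C2. The fallback replaces catalyst control by a stereospecific substitution on a resolved branched electrophile. It sets out from 3: addition of vinylmagnesium bromide (THF, −78 °C) would give rac-5-(benzyloxy)pent-1-en-3-ol F1. Lipase-catalysed acetylation (Novozym 435, vinyl acetate), stopped short of half conversion, would give the fast-reacting (3S)-5-(benzyloxy)pent-1-en-3-yl acetate F2. Methanolysis (K2CO3, MeOH) would give (3S)-5-(benzyloxy)pent-1-en-3-ol F3, and n-BuLi then Boc2O (THF, −78 °C to rt) would give (3S)-5-(benzyloxy)pent-1-en-3-yl tert-butyl carbonate F4. Rhodium-catalysed allylic etherification of F4 with cuprous alkoxide 8 (RhCl(PPh3)3, P(OMe)3, THF, 0 °C to rt) should proceed at the carbon bearing the leaving group with net retention, and comes back to the route at 9.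

Step 7. Palladium hydride may shift C3=C4 toward O1 before hydrogen is added, which would erase C2 or C5 and re-form it without control, or the ring allylic C–O bonds may be hydrogenolysed. The fallback separates the two tasks and removes the metal from the alkene reduction. It sets out from 10: diimide generated from 2-nitrobenzenesulfonylhydrazide and Et3N (CH2Cl2, rt) would transfer hydrogen to C3=C4 in a concerted syn fashion and give (2R,5R)-2-[2-(benzyloxy)ethyl]-5-butyloxolane F5. Hydrogenolysis of the benzyl ether on the saturated ring (H2, Pd(OH)2/C, EtOH) comes back to the route at 11.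

Step 9. The basic Grignard reagent may deprotonate the α-CH2 of the aldehyde, and the enolate may expel the ring oxygen and re-close without control, epimerising C2; β-hydride reduction of the aldehyde may also compete. The fallback moves to the carboxylic acid oxidation level and an acyl substitution. It sets out from 12: Pinnick oxidation (NaClO2, NaH2PO4, 2-methylbut-2-ene, t-BuOH/H2O) would give [(2R,5R)-5-butyloxolan-2-yl]acetic acid F6. Coupling with N,O-dimethylhydroxylamine hydrochloride (EDC hydrochloride, iPr2NEt, CH2Cl2) would give 2-[(2R,5R)-5-butyloxolan-2-yl]-N-methoxy-N-methylacetamide F7. Addition of tetradecylmagnesium bromide 14 (THF, 0 °C) forms a stable chelated tetrahedral intermediate that gives the ketone on work-up, coming back to the route at 16 and making step 10 unnecessary.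

**Further compounds**
F1 | step 5 | rac-5-(benzyloxy)pent-1-en-3-ol | C=CC(O)CCOCc1ccccc1
F2 | step 5 | (3S)-5-(benzyloxy)pent-1-en-3-yl acetate | C=C[C@@H](OC(C)=O)CCOCc1ccccc1
F3 | step 5 | (3S)-5-(benzyloxy)pent-1-en-3-ol | C=C[C@@H](O)CCOCc1ccccc1
F4 | step 5 | (3S)-5-(benzyloxy)pent-1-en-3-yl tert-butyl carbonate | C=C[C@@H](OC(=O)OC(C)(C)C)CCOCc1ccccc1
F5 | step 7 | (2R,5R)-2-[2-(benzyloxy)ethyl]-5-butyloxolane | c1ccccc1COCC[C@H]2CC[C@@H](CCCC)O2
F6 | step 9 | [(2R,5R)-5-butyloxolan-2-yl]acetic acid | OC(=O)C[C@H]1CC[C@@H](CCCC)O1
F7 | step 9 | 2-[(2R,5R)-5-butyloxolan-2-yl]-N-methoxy-N-methylacetamide | CON(C)C(=O)C[C@H]1CC[C@@H](CCCC)O1
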